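## Retrosynthetic overview
1. Target ⇐ fluoride-mediated global desilylation of the fully protected ester. The C8–O acyl bond ⇐ 6β,8α-diol plus a Roche-ester-derived acid, since the equatorial 8-OH acylates ahead of the hindered axial 6-OH.
2. C8 (α-OH) ⇐ reduction of an 8-ketone directed by the 6β-OH. C6 and C7 ⇐ reductive opening of a β-configured 6,7-epoxy-8-ketone, made by OH-directed epoxidation of a dienol obtained by CBS reduction.
3. C7–C11 bond ⇐ Stille coupling of a 2-iodoenone with an α-stannyl acrylate.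
4. Iodoenone ⇐ 3-methyl-3-vinyl-4-isopropenylcyclohexanone by allylic hydroxylation, dehydrogenation and α-iodination.
5. Rings: no carbocycle is built. The cyclohexane is the six-membered ring of (+)-verbenone: vinyl conjugate addition sets C10, then cyclobutane cleavage releases the ring and the C5 side chain. Only a transient oxirane is formed and reopened.

Assumption: elemane numbering is used (C10 = quaternary ring carbon, then C5, C6, C7, C8, C9; β = face of the C10 methyl); the SMILES is read as 5R,6S,7S,8S,10S,2'S (6-OH β/axial, 8-O α/equatorial); (1R,5R)-(+)-verbenone is taken as a catalogue chemical; TBS = tert-butyldimethylsilyl, TBSO = its oxy group, TMSE = 2-(trimethylsilyl)ethyl.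

## Route

Step 1
Reactants: 1 (1R,5R)-(+)-verbenone = (1R,5R)-4,6,6-trimethylbicyclo[3.1.1]hept-3-en-2-one
Product: 2 (1R,4S,5S)-4-ethenyl-4,6,6-trimethylbicyclo[3.1.1]heptan-2-one
Conditions: CH2=CHMgBr (1.5 equiv), CuI (20 mol %), THF, −40 → 0 °C; then 1 M HCl
Reagents that add atoms: vinylmagnesium bromide, C=C[Mg]Br
Why: Copper-catalysed conjugate (1,4-) addition of the vinyl Grignard reagent reaches the β-carbon only from the face opposite the gem-dimethyl bridge, so the new quaternary centre (future C10, S) has vinyl anti and methyl syn to the carbon that becomes the C5 side chain.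

Step 2
Reactants: 2 (1R,4S,5S)-4-ethenyl-4,6,6-trimethylbicyclo[3.1.1]heptan-2-one
Product: 4 (3S,4S)-3-ethenyl-3-methyl-4-(prop-1-en-2-yl)cyclohexan-1-one, via enol acetate 3 (not isolated)
Conditions: BF3·OEt2, Zn(OAc)2, Ac2O, 0 °C → rt; aqueous work-up, crude material then K2CO3 (cat.), MeOH, 0 °C
Reagents that add atoms: acetic anhydride, CC(=O)OC(C)=O (supplies the acetyl group of 3; no reagent atom remains in 4)
Why: Lewis-acid-induced cyclobutane fragmentation (retro-aldol-type heterolysis of the C1–C6 bond next to the activated carbonyl) gives a tertiary cation that loses a proton to form the isopropenyl group while the enolate oxygen is acetylated, and base-catalysed transesterification then frees the ketone without touching C5 or C10, so the trans vinyl/isopropenyl relationship carries over.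

Step 3
Reactants: 4 (3S,4S)-3-ethenyl-3-methyl-4-(prop-1-en-2-yl)cyclohexan-1-one
Product: 5 (3S,4R)-3-ethenyl-4-(3-hydroxyprop-1-en-2-yl)-3-methylcyclohexan-1-one
Conditions: SeO2 (0.3 equiv), t-BuOOH (2.5 equiv), salicylic acid (cat.), CH2Cl2, 0 °C → rt
Reagents that add atoms: tert-butyl hydroperoxide, CC(C)(C)OO; selenium dioxide (catalytic oxygen carrier), O=[Se]=O
Why: Sharpless-type SeO2/t-BuOOH allylic hydroxylation (ene reaction then [2,3]-sigmatropic shift) can engage only the isopropenyl group, because the vinyl group has no allylic hydrogen, and it takes the methyl C–H rather than the C5–H shielded by the neighbouring quaternary carbon, creating no stereocentre.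

Step 4
Reactants: 5 (3S,4R)-3-ethenyl-4-(3-hydroxyprop-1-en-2-yl)-3-methylcyclohexan-1-one
Product: 6 (3S,4R)-4-[3-(TBSO)prop-1-en-2-yl]-3-ethenyl-3-methylcyclohexan-1-one
Conditions: TBSCl, imidazole, CH2Cl2, 0 °C → rt
Reagents that add atoms: tert-butyldimethylsilyl chloride, CC(C)(C)[Si](C)(C)Cl
Why: Imidazole-promoted silylation (Corey protocol) masks the primary allylic alcohol so that it cannot direct the later vanadium epoxidation, and no stereocentre is affected.

Step 5
Reactants: 6 (3S,4R)-4-[3-(TBSO)prop-1-en-2-yl]-3-ethenyl-3-methylcyclohexan-1-one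
Product: 7 (4R,5S)-4-[3-(TBSO)prop-1-en-2-yl]-5-ethenyl-5-methylcyclohex-2-en-1-one
Conditions: IBX (1.5 equiv), DMSO/PhF, 70 °C
Reagents that add atoms: none
Why: IBX-mediated α,β-dehydrogenation (Nicolaou oxidation) can only introduce the C6=C7 double bond, since the other α-carbon (C9) is flanked by quaternary C10, and over-oxidation to a dienone is impossible for the same reason.

Step 6
Reactants: 7 (4R,5S)-4-[3-(TBSO)prop-1-en-2-yl]-5-ethenyl-5-methylcyclohex-2-en-1-one
Product: 8 (4R,5S)-4-[3-(TBSO)prop-1-en-2-yl]-5-ethenyl-2-iodo-5-methylcyclohex-2-en-1-one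
Conditions: I2 (1.5 equiv), pyridine/CH2Cl2 (1:1), 0 °C → rt
Reagents that add atoms: iodine, II
Why: Johnson α-iodination (Baylis–Hillman-type addition of pyridine, iodination, elimination) functionalises only the electron-poor enone carbon C7 and leaves the isolated alkenes alone.

Step 7
Reactants: 9 propiolic acid; 10 2-(trimethylsilyl)ethanol
Product: 11 2-(trimethylsilyl)ethyl propiolate
Conditions: DCC, DMAP (cat.), CH2Cl2, −20 → 0 °C
Reagents that add atoms: none
Why: Steglich esterification at low temperature gives the fluoride-labile TMSE ester without conjugate addition to the alkyne.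

Step 8
Reactants: 11 2-(trimethylsilyl)ethyl propiolate
Product: 12 2-(trimethylsilyl)ethyl 2-(tributylstannyl)prop-2-enoate
Conditions: Bu3SnH (1.05 equiv), Pd(PPh3)4 (2 mol %), THF, 0 °C → rt
Reagents that add atoms: tributyltin hydride, CCCC[SnH](CCCC)CCCC
Why: Palladium-catalysed syn-hydrostannation of the alkynoate delivers hydride to the β-carbon and tin to the α-carbon, giving mainly the α-stannyl acrylate, which is separable from the minor (E)-β-isomer.

Step 9
Reactants: 8 (4R,5S)-4-[3-(TBSO)prop-1-en-2-yl]-5-ethenyl-2-iodo-5-methylcyclohex-2-en-1-one; 12 2-(trimethylsilyl)ethyl 2-(tributylstannyl)prop-2-enoate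
Product: 13 2-(trimethylsilyl)ethyl 2-{(3R,4S)-3-[3-(TBSO)prop-1-en-2-yl]-4-ethenyl-4-methyl-6-oxocyclohex-1-en-1-yl}prop-2-enoate
Conditions: Pd2(dba)3 (5 mol %), AsPh3 (20 mol %), CuI (20 mol %), NMP, rt → 45 °C; used promptly
Reagents that add atoms: none
Why: Copper-assisted Stille cross-coupling joins the two sp2 carbons (C7–C11) under neutral conditions, so the base-sensitive doubly allylic C5–H, the silyl ether and the TMSE ester survive, and no stereocentre is formed.

Step 10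
Reactants: 13 2-(trimethylsilyl)ethyl 2-{(3R,4S)-3-[3-(TBSO)prop-1-en-2-yl]-4-ethenyl-4-methyl-6-oxocyclohex-1-en-1-yl}prop-2-enoate
Product: 14 2-(trimethylsilyl)ethyl 2-{(3R,4S,6R)-3-[3-(TBSO)prop-1-en-2-yl]-4-ethenyl-6-hydroxy-4-methylcyclohex-1-en-1-yl}prop-2-enoate (8β-OH)
Conditions: (S)-Me-CBS (0.3 equiv), catecholborane (2 equiv), toluene, −78 °C; MeOH, then pH 7 buffer
Reagents that add atoms: none
Why: In this Corey–Bakshi–Shibata reduction the substituted C7 alkenyl arm acts as the large group, so the (S)-catalyst delivers hydride to the α-face and gives the 8β (8R) allylic alcohol under catalyst control, while catecholborane at −78 °C reduces neither the acrylate nor the isolated alkenes.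

Step 11
Reactants: 14 2-(trimethylsilyl)ethyl 2-{(3R,4S,6R)-3-[3-(TBSO)prop-1-en-2-yl]-4-ethenyl-6-hydroxy-4-methylcyclohex-1-en-1-yl}prop-2-enoate
Product: 15 2-(trimethylsilyl)ethyl 2-{(1R,2R,4S,5R,6S)-5-[3-(TBSO)prop-1-en-2-yl]-4-ethenyl-2-hydroxy-4-methyl-7-oxabicyclo[4.1.0]heptan-1-yl}prop-2-enoate (6β,7β-epoxide)
Conditions: VO(acac)2 (5 mol %), t-BuOOH (1.5 equiv), CH2Cl2, 0 °C
Reagents that add atoms: tert-butyl hydroperoxide, CC(C)(C)OO
Why: Vanadium-catalysed hydroxyl-directed (Sharpless–Michaelson) epoxidation transfers oxygen within the alkoxide–peroxide complex, so only the allylic C6=C7 bond reacts and the oxirane forms syn to the 8β-OH, which sets the C6–O bond on the β-face (6S).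

Step 12
Reactants: 15 2-(trimethylsilyl)ethyl 2-{(1R,2R,4S,5R,6S)-5-[3-(TBSO)prop-1-en-2-yl]-4-ethenyl-2-hydroxy-4-methyl-7-oxabicyclo[4.1.0]heptan-1-yl}prop-2-enoate
Product: 16 2-(trimethylsilyl)ethyl 2-{(1S,4S,5R,6S)-5-[3-(TBSO)prop-1-en-2-yl]-4-ethenyl-4-methyl-2-oxo-7-oxabicyclo[4.1.0]heptan-1-yl}prop-2-enoate
Conditions: Dess–Martin periodinane (1.3 equiv), NaHCO3, CH2Cl2, 0 °C → rt
Reagents that add atoms: none
Why: Buffered Dess–Martin oxidation converts the secondary alcohol into the ketone under near-neutral conditions that leave the vinyl oxirane, the silyl groups and the existing stereocentres untouched.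

Step 13
Reactants: 16 2-(trimethylsilyl)ethyl 2-{(1S,4S,5R,6S)-5-[3-(TBSO)prop-1-en-2-yl]-4-ethenyl-4-methyl-2-oxo-7-oxabicyclo[4.1.0]heptan-1-yl}prop-2-enoate
Product: 17 2-(trimethylsilyl)ethyl 2-{(1S,2S,3R,4S)-3-[3-(TBSO)prop-1-en-2-yl]-4-ethenyl-2-hydroxy-4-methyl-6-oxocyclohexyl}prop-2-enoate (6β-OH, 7α-H)
Conditions: SmI2 (2.2 equiv), THF/MeOH (4:1), −90 °C, 10 min; pH 7 buffer; used crude
Reagents that add atoms: none
Why: Samarium diiodide reduction of the α,β-epoxy ketone (Molander conditions) cleaves only the Cα–O bond (C7–O), so the 6β C–O bond is retained, and kinetic axial protonation at C7 from the open α-face places the acrylate equatorial (7S), which is also the thermodynamically preferred epimer.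

Step 14
Reactants: 17 2-(trimethylsilyl)ethyl 2-{(1S,2S,3R,4S)-3-[3-(TBSO)prop-1-en-2-yl]-4-ethenyl-2-hydroxy-4-methyl-6-oxocyclohexyl}prop-2-enoate
Product: 18 2-(trimethylsilyl)ethyl 2-{(1R,2S,3R,4S,6S)-3-[3-(TBSO)prop-1-en-2-yl]-4-ethenyl-2,6-dihydroxy-4-methylcyclohexyl}prop-2-enoate (6β,8α-diol)
Conditions: Me4NBH(OAc)3 (5 equiv), MeCN/AcOH (1:1), −30 °C; aq. Rochelle salt
Reagents that add atoms: none
Why: In the Evans–Saksena hydroxyl-directed reduction the axial 6β-OH displaces an acetate on boron and hydride is delivered intramolecularly to the β-face of the C8 carbonyl, giving the equatorial 8α-alcohol (8S, 1,3-anti diol), while the acrylate is inert to triacetoxyborohydride.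

Step 15
Reactants: 19 methyl (S)-3-hydroxy-2-methylpropanoate ((S)-Roche ester)
Product: 20 methyl (S)-3-(TBSO)-2-methylpropanoate
Conditions: TBSCl, imidazole, CH2Cl2, 0 °C → rt
Reagents that add atoms: tert-butyldimethylsilyl chloride, CC(C)(C)[Si](C)(C)Cl
Why: Imidazole-promoted silylation protects the primary alcohol, and the (S)-stereocentre from the chiral pool is not involved.

Step 16
Reactants: 20 methyl (S)-3-(TBSO)-2-methylpropanoate
Product: 21 (S)-3-(TBSO)-2-methylpropanoic acid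
Conditions: LiOH·H2O, THF/MeOH/H2O, 0 °C → rt; 1 M HCl to pH 3–4
Reagents that add atoms: lithium hydroxide, [Li+].[OH-]
Why: Mild saponification followed by careful acidification gives the acid without epimerising the α-stereocentre or losing the TBS ether.

Step 17
Reactants: 18 2-(trimethylsilyl)ethyl 2-{(1R,2S,3R,4S,6S)-3-[3-(TBSO)prop-1-en-2-yl]-4-ethenyl-2,6-dihydroxy-4-methylcyclohexyl}prop-2-enoate; 21 (S)-3-(TBSO)-2-methylpropanoic acid
Product: 22 2-(trimethylsilyl)ethyl 2-{(1S,2S,3R,4S,6S)-3-[3-(TBSO)prop-1-en-2-yl]-4-ethenyl-2-hydroxy-4-methyl-6-[(2S)-3-(TBSO)-2-methylpropanoyloxy]cyclohexyl}prop-2-enoate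
Conditions: 21 (1.2 equiv), EDC·HCl (1.5 equiv), DMAP (0.2 equiv), CH2Cl2, 0 °C → rt
Reagents that add atoms: none
Why: Steglich-type carbodiimide esterification is sterically selective for the equatorial 8α-OH, because the axial 6β-OH is flanked by two branched substituents and is syn-axial to the C10 methyl, and configuration at C8 and at the acid α-carbon is retained.

Step 18
Reactants: 22 2-(trimethylsilyl)ethyl 2-{(1S,2S,3R,4S,6S)-3-[3-(TBSO)prop-1-en-2-yl]-4-ethenyl-2-hydroxy-4-methyl-6-[(2S)-3-(TBSO)-2-methylpropanoyloxy]cyclohexyl}prop-2-enoate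
Product: 23 2-[(1S,2S,3R,4S,6S)-4-ethenyl-2-hydroxy-6-{[(2S)-3-hydroxy-2-methylpropanoyl]oxy}-3-(3-hydroxyprop-1-en-2-yl)-4-methylcyclohexyl]prop-2-enoic acid (target)
Conditions: TASF (8 equiv), DMF/H2O (20:1), 0 °C → rt; cold dilute HCl to pH 4
Reagents that add atoms: none
Why: Fluoride-induced global desilylation removes both TBS ethers and fragments the TMSE ester (β-elimination to ethene and Me3SiF) to a carboxylate that cannot lactonise onto the 6-OH, and gentle acidification gives the target with all six stereocentres unchanged.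

## Compound list
1 | (1R,5R)-(+)-verbenone | CC1=CC(=O)[C@@H]2C[C@H]1C2(C)C | starting material
2 | (1R,4S,5S)-4-ethenyl-4,6,6-trimethylbicyclo[3.1.1]heptan-2-one | C[C@@]1(C=C)CC(=O)[C@@H]2C[C@H]1C2(C)C | intermediate
3 | (4S,5S)-5-ethenyl-5-methyl-4-(prop-1-en-2-yl)cyclohex-1-en-1-yl acetate (not isolated) | C[C@@]1(C=C)CC(OC(C)=O)=CC[C@H]1C(C)=C | intermediate
4 | (3S,4S)-3-ethenyl-3-methyl-4-(prop-1-en-2-yl)cyclohexan-1-one | C[C@@]1(C=C)CC(=O)CC[C@H]1C(C)=C | intermediate
5 | (3S,4R)-3-ethenyl-4-(3-hydroxyprop-1-en-2-yl)-3-methylcyclohexan-1-one | C[C@@]1(C=C)CC(=O)CC[C@H]1C(=C)CO | intermediate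
6 | (3S,4R)-4-[3-(TBSO)prop-1-en-2-yl]-3-ethenyl-3-methylcyclohexan-1-one | C[C@@]1(C=C)CC(=O)CC[C@H]1C(=C)CO[Si](C)(C)C(C)(C)C | intermediate
7 | (4R,5S)-4-[3-(TBSO)prop-1-en-2-yl]-5-ethenyl-5-methylcyclohex-2-en-1-one | C[C@@]1(C=C)CC(=O)C=C[C@H]1C(=C)CO[Si](C)(C)C(C)(C)C | intermediate
8 | (4R,5S)-4-[3-(TBSO)prop-1-en-2-yl]-5-ethenyl-2-iodo-5-methylcyclohex-2-en-1-one | C[C@@]1(C=C)CC(=O)C(I)=C[C@H]1C(=C)CO[Si](C)(C)C(C)(C)C | intermediate
9 | propiolic acid | C#CC(=O)O | starting material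
10 | 2-(trimethylsilyl)ethanol | C[Si](C)(C)CCO | starting material
11 | 2-(trimethylsilyl)ethyl propiolate | C#CC(=O)OCC[Si](C)(C)C | intermediate
12 | 2-(trimethylsilyl)ethyl 2-(tributylstannyl)prop-2-enoate | C=C(C(=O)OCC[Si](C)(C)C)[Sn](CCCC)(CCCC)CCCC | intermediate
13 | TMSE 2-{(3R,4S)-3-[3-(TBSO)prop-1-en-2-yl]-4-ethenyl-4-methyl-6-oxocyclohex-1-en-1-yl}prop-2-enoate | C[C@@]1(C=C)CC(=O)C(C(=C)C(=O)OCC[Si](C)(C)C)=C[C@H]1C(=C)CO[Si](C)(C)C(C)(C)C | intermediate
14 | TMSE 2-{(3R,4S,6R)-3-[3-(TBSO)prop-1-en-2-yl]-4-ethenyl-6-hydroxy-4-methylcyclohex-1-en-1-yl}prop-2-enoate | C[C@@]1(C=C)C[C@@H](O)C(C(=C)C(=O)OCC[Si](C)(C)C)=C[C@H]1C(=C)CO[Si](C)(C)C(C)(C)C | intermediate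
15 | TMSE 2-{(1R,2R,4S,5R,6S)-5-[3-(TBSO)prop-1-en-2-yl]-4-ethenyl-2-hydroxy-4-methyl-7-oxabicyclo[4.1.0]heptan-1-yl}prop-2-enoate | C[C@@]1(C=C)C[C@@H](O)[C@@]2(C(=C)C(=O)OCC[Si](C)(C)C)O[C@H]2[C@H]1C(=C)CO[Si](C)(C)C(C)(C)C | intermediate
16 | TMSE 2-{(1S,4S,5R,6S)-5-[3-(TBSO)prop-1-en-2-yl]-4-ethenyl-4-methyl-2-oxo-7-oxabicyclo[4.1.0]heptan-1-yl}prop-2-enoate | C[C@@]1(C=C)CC(=O)[C@@]2(C(=C)C(=O)OCC[Si](C)(C)C)O[C@H]2[C@H]1C(=C)CO[Si](C)(C)C(C)(C)C | intermediate
17 | TMSE 2-{(1S,2S,3R,4S)-3-[3-(TBSO)prop-1-en-2-yl]-4-ethenyl-2-hydroxy-4-methyl-6-oxocyclohexyl}prop-2-enoate | C[C@@]1(C=C)CC(=O)[C@@H](C(=C)C(=O)OCC[Si](C)(C)C)[C@@H](O)[C@H]1C(=C)CO[Si](C)(C)C(C)(C)C | intermediate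
18 | TMSE 2-{(1R,2S,3R,4S,6S)-3-[3-(TBSO)prop-1-en-2-yl]-4-ethenyl-2,6-dihydroxy-4-methylcyclohexyl}prop-2-enoate | C[C@@]1(C=C)C[C@H](O)[C@@H](C(=C)C(=O)OCC[Si](C)(C)C)[C@@H](O)[C@H]1C(=C)CO[Si](C)(C)C(C)(C)C | intermediate
19 | methyl (S)-3-hydroxy-2-methylpropanoate | COC(=O)[C@@H](C)CO | starting material
20 | methyl (S)-3-(TBSO)-2-methylpropanoate | COC(=O)[C@@H](C)CO[Si](C)(C)C(C)(C)C | intermediate
21 | (S)-3-(TBSO)-2-methylpropanoic acid | OC(=O)[C@@H](C)CO[Si](C)(C)C(C)(C)C | intermediate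
22 | TMSE 2-{(1S,2S,3R,4S,6S)-3-[3-(TBSO)prop-1-en-2-yl]-4-ethenyl-2-hydroxy-4-methyl-6-[(2S)-3-(TBSO)-2-methylpropanoyloxy]cyclohexyl}prop-2-enoate | C[C@@]1(C=C)C[C@H](OC(=O)[C@@H](C)CO[Si](C)(C)C(C)(C)C)[C@@H](C(=C)C(=O)OCC[Si](C)(C)C)[C@@H](O)[C@H]1C(=C)CO[Si](C)(C)C(C)(C)C | intermediate
23 | 2-[(1S,2S,3R,4S,6S)-4-ethenyl-2-hydroxy-6-{[(2S)-3-hydroxy-2-methylpropanoyl]oxy}-3-(3-hydroxyprop-1-en-2-yl)-4-methylcyclohexyl]prop-2-enoic acid | C=C[C@]1(C)C[C@H](OC(=O)[C@@H](C)CO)[C@@H](C(=C)C(=O)O)[C@@H](O)[C@H]1C(=C)CO | target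

## Step count and weak points
Total step count: 18.
Longest linear sequence: 14 (steps 1–6, 9–14, 17, 18).

**Step 9 (Stille coupling).**
- Risk: α-stannyl acrylates transfer slowly and can give cine-substitution. Product 13 is a doubly acceptor-substituted diene that may dimerise.
- Fallback: sets out from 8 and comes back at 13. Iodoenone 8 is coupled with tributyl(ethynyl)stannane, the fastest-transferring class of stannane, to give (4R,5S)-4-[3-(TBSO)prop-1-en-2-yl]-5-ethenyl-2-ethynyl-5-methylcyclohex-2-en-1-one F1, a stable enynone. The acrylate is then assembled on the ring by Markovnikov-selective palladium-catalysed hydroalkoxycarbonylation of the terminal alkyne (Pd(OAc)2, 2-pyridyldiphenylphosphine, catalytic MsOH, CO) with alcohol 10 as the nucleophile. This delivers 13 immediately before its reduction.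

**Step 13 (SmI2 opening next to an acrylate).**
- Risk: competing acrylate reduction, γ-protonation or isomerisation to the tetrasubstituted C7=C11 alkene, or dehydration back to 13.
- Fallback: sets out from 15 and comes back at 17. The vinyl oxirane of 15 undergoes Tsuji–Shimizu hydrogenolysis (Pd2(dba)3, PBu3, HCO2H, Et3N). Pd(0) ionises the C7–O bond anti, from the α-face, and hydride passes from palladium to the more substituted allyl terminus C7 on that face. This gives 2-(trimethylsilyl)ethyl 2-{(1R,2S,3R,4S,6R)-3-[3-(TBSO)prop-1-en-2-yl]-4-ethenyl-2,6-dihydroxy-4-methylcyclohexyl}prop-2-enoate F2 (6β,8β-diol, 7α-H). The less hindered 8-OH is then oxidised selectively (catalytic TEMPO, PhI(OAc)2) to 17.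

**Step 18 (final deprotection).**
- Risk: the free 6β-OH can lactonise onto the TMSE ester under basic fluoride, or onto the acid during acidification.
- Fallback: sets out from 22 and comes back at 23. The 6-OH is first capped (TESOTf, 2,6-lutidine, −78 → 0 °C) to give 2-(trimethylsilyl)ethyl 2-{(1R,2S,3R,4S,6S)-3-[3-(TBSO)prop-1-en-2-yl]-4-ethenyl-4-methyl-6-[(2S)-3-(TBSO)-2-methylpropanoyloxy]-2-(triethylsilyloxy)cyclohexyl}prop-2-enoate F3. With TASF the unhindered TMSE ester should fragment to the non-electrophilic carboxylate before the crowded axial TES ether is lost. Continued exposure then removes all silyl ethers and gives 23.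

## Further compounds
F1 | step 9 | (4R,5S)-4-[3-(TBSO)prop-1-en-2-yl]-5-ethenyl-2-ethynyl-5-methylcyclohex-2-en-1-one | C[C@@]1(C=C)CC(=O)C(C#C)=C[C@H]1C(=C)CO[Si](C)(C)C(C)(C)C
F2 | step 13 | 2-(trimethylsilyl)ethyl 2-{(1R,2S,3R,4S,6R)-3-[3-(TBSO)prop-1-en-2-yl]-4-ethenyl-2,6-dihydroxy-4-methylcyclohexyl}prop-2-enoate | C[C@@]1(C=C)C[C@@H](O)[C@@H](C(=C)C(=O)OCC[Si](C)(C)C)[C@@H](O)[C@H]1C(=C)CO[Si](C)(C)C(C)(C)C
F3 | step 18 | 2-(trimethylsilyl)ethyl 2-{(1R,2S,3R,4S,6S)-3-[3-(TBSO)prop-1-en-2-yl]-4-ethenyl-4-methyl-6-[(2S)-3-(TBSO)-2-methylpropanoyloxy]-2-(triethylsilyloxy)cyclohexyl}prop-2-enoate | C[C@@]1(C=C)C[C@H](OC(=O)[C@@H](C)CO[Si](C)(C)C(C)(C)C)[C@@H](C(=C)C(=O)OCC[Si](C)(C)C)[C@@H](O[Si](CC)(CC)CC)[C@H]1C(=C)CO[Si](C)(C)C(C)(C)C
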